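Numbering: ring A = 3,4-dimethoxyphenyl, ring B = 4-allyl-2,6-dimethoxyphenyl; C7 = carbinol carbon on ring A, C8 = carbon bearing the ring B oxygen, C9 = methyl.
Cuts: the C7–H bond (carbinol back to the aryl ketone, with one inversion at C7 in between), the C8–O ether bond to ring B (back to an α-bromo ketone and a phenol), and the C4–allyl bond of ring B (back to an O-allyl ether).
Forward: no ring is formed; the allyl group is brought onto ring B (O-allylation, para-Claisen), the propiophenone of ring A is brominated at C8, the halves are joined at C8–O, the C7 ketone is reduced and C7 is inverted.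
Stereochemistry: C7 and C8 are fixed together (7R,8R, threo) when a chiral ruthenium hydride reduces the racemic ketone with dynamic kinetic resolution; a Mitsunobu inversion at C7 then gives the (7S,8R)-erythro target.
Enabling feature: C8 bears a single hydrogen between the C7 carbonyl, conjugated with ring A, and the ether oxygen to ring B, so it enolises and racemises while the ketone is being reduced.

Key step: step 5

Assumption: the reduction is taken to be threo-selective (hydride anti to the C8–O bond, as in the benzoin to hydrobenzoin case); if it proved erythro-selective, the (R,R) catalyst would give the target directly and the inversion would fall away.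

Step 1
Reactants: 1 2,6-dimethoxyphenol; 2 allyl bromide
Product: 3 allyl 2,6-dimethoxyphenyl ether
Conditions: K2CO3, acetone, reflux
Reagents that add atoms: none
Why: Williamson ether synthesis: the potassium phenoxide of 1 displaces bromide from the primary allylic halide 2 in an SN2 step, and K2CO3 in acetone favours O- over C-allylation.

Step 2
Reactants: 3 allyl 2,6-dimethoxyphenyl ether
Product: 6 4-allyl-2,6-dimethoxyphenol, via ortho-dienone 4 (not isolated), via para-dienone 5 (not isolated)
Conditions: PhNEt2, 200 °C, N2
Reagents that add atoms: none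
Why: Aromatic Claisen rearrangement in its para variant: the [3,3] shift onto a methoxy-blocked ortho carbon gives dienone 4, which cannot tautomerise, so a Cope [3,3] shift moves the allyl group on to C4 (dienone 5) and enolisation restores the aromatic ring.

Step 3
Reactants: 7 1-(3,4-dimethoxyphenyl)propan-1-one
Product: 8 racemic 2-bromo-1-(3,4-dimethoxyphenyl)propan-1-one
Conditions: CuBr2 (2 equiv), EtOAc–CHCl3 (1:1), reflux
Reagents that add atoms: copper dibromide (CuBr2), Br[Cu]Br
Why: Ketone α-halogenation through the enol: CuBr2 delivers bromine to C8, the only enolisable position, while free bromine stays low so that the electron-rich ring A is not brominated; the racemate is what step 5 needs.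

Step 4
Reactants: 8 racemic 2-bromo-1-(3,4-dimethoxyphenyl)propan-1-one; 6 4-allyl-2,6-dimethoxyphenol
Product: 9 racemic 2-(4-allyl-2,6-dimethoxyphenoxy)-1-(3,4-dimethoxyphenyl)propan-1-one
Conditions: K2CO3, butanone, reflux
Reagents that add atoms: none
Why: Williamson-type SN2 etherification: the phenoxide of 6 displaces bromide from C8, a secondary carbon activated by the neighbouring carbonyl, which forms the C8–O bond; no stereocontrol is needed because step 5 is stereoconvergent.

Step 5
Reactants: 9 racemic 2-(4-allyl-2,6-dimethoxyphenoxy)-1-(3,4-dimethoxyphenyl)propan-1-one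
Product: 12 (1R,2R)-2-(4-allyl-2,6-dimethoxyphenoxy)-1-(3,4-dimethoxyphenyl)propan-1-ol (the (7R,8R)-threo alcohol), via enol 10 (not isolated), via (R)-ketone 11 (not isolated)
Conditions: RuCl[(S,S)-TsDPEN](p-cymene) (2 mol %; TsDPEN = N-tosyl-1,2-diphenylethylenediamine), HCO2H (3 equiv), DBU (3.5 equiv), degassed DMF, 40 °C, N2
Reagents that add atoms: none
Why: The 18-electron hydride RuH[(S,S)-TsDPEN](p-cymene), formed from the chloride, base and formate with loss of CO2, passes Ru–H and N–H to the C7=O group through a six-membered outer-sphere transition state and so forms the C7–H bond, while free DBU interconverts the two C8 enantiomers of 9 through enol 10. The closest known reaction type is the asymmetric transfer hydrogenation with dynamic kinetic resolution of racemic α-oxygenated aryl ketones by arene–ruthenium monosulfonyl-diamine catalysts (benzoin to hydrobenzoin, α-alkoxy β-keto esters). No ring closes. C7 (R) is controlled by the catalyst, whose (S,S) ligand places ring A under the p-cymene ligand and thereby fixes the carbonyl face; C8 (R) is controlled by kinetic selection of ketone 11, the enantiomer that can hold its C8–O bond anti to the incoming hydride with C8–H rather than the C9 methyl beside the trajectory (Felkin–Anh arrangement), which leads to the threo alcohol. The step needs face selectivity at C7, a rate preference for one C8 enantiomer and racemisation faster than reduction; the last is secured by the acidity of C8–H between the aryl ketone and the aryloxy oxygen together with the slight excess of DBU over formic acid, and the electron-rich ring A slows hydride transfer to the benefit of the equilibration. Alcohol 12 has no carbonyl next to C8 and cannot epimerise, and the allyl alkene is left alone because the saturated ruthenium hydride has no free coordination site.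

Step 6
Reactants: 12 (1R,2R)-2-(4-allyl-2,6-dimethoxyphenoxy)-1-(3,4-dimethoxyphenyl)propan-1-ol
Product: 14 (1S,2R)-2-(4-allyl-2,6-dimethoxyphenoxy)-1-(3,4-dimethoxyphenyl)propyl 4-nitrobenzoate, via alkoxyphosphonium salt 13 (not isolated)
Conditions: 4-O2NC6H4CO2H, PPh3, DIAD, toluene, −20 to 0 °C
Reagents that add atoms: 4-nitrobenzoic acid, O=C(O)c1ccc(cc1)[N+](=O)[O-]
Why: Mitsunobu reaction: the C7 hydroxyl is activated as alkoxyphosphonium 13 and displaced by 4-nitrobenzoate in an SN2 step with inversion (7R to 7S), the acidic nucleophile, non-polar solvent and low temperature holding back ionisation of the electron-rich benzylic centre, and C8 is not touched.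

Step 7
Reactants: 14 (1S,2R)-2-(4-allyl-2,6-dimethoxyphenoxy)-1-(3,4-dimethoxyphenyl)propyl 4-nitrobenzoate
Product: 15 (1S,2R)-2-(4-allyl-2,6-dimethoxyphenoxy)-1-(3,4-dimethoxyphenyl)propan-1-ol (CNP0106299.1, the (7S,8R)-erythro target)
Conditions: K2CO3 (0.2 equiv), MeOH–THF, rt
Reagents that add atoms: none
Why: Base-catalysed transesterification (methanolysis) of the activated aryl ester breaks only the acyl–oxygen bond, so C7 keeps its S configuration, and C8, no longer next to a carbonyl, cannot epimerise.

Compound list
1 | 2,6-dimethoxyphenol | COc1cccc(OC)c1O | starting material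
2 | allyl bromide | C=CCBr | starting material
3 | allyl 2,6-dimethoxyphenyl ether | C=CCOc1c(OC)cccc1OC | intermediate
4 | 6-allyl-2,6-dimethoxycyclohexa-2,4-dien-1-one (ortho-dienone, racemic, formed in the flask) | C=CCC1(OC)C=CC=C(OC)C1=O | intermediate
5 | 4-allyl-2,6-dimethoxycyclohexa-2,5-dien-1-one (para-dienone, formed in the flask) | C=CCC1C=C(OC)C(=O)C(OC)=C1 | intermediate
6 | 4-allyl-2,6-dimethoxyphenol | C=CCc1cc(OC)c(O)c(OC)c1 | intermediate
7 | 1-(3,4-dimethoxyphenyl)propan-1-one | CCC(=O)c1ccc(OC)c(OC)c1 | starting material
8 | racemic 2-bromo-1-(3,4-dimethoxyphenyl)propan-1-one | CC(Br)C(=O)c1ccc(OC)c(OC)c1 | intermediate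
9 | racemic 2-(4-allyl-2,6-dimethoxyphenoxy)-1-(3,4-dimethoxyphenyl)propan-1-one | C=CCc1cc(OC)c(OC(C)C(=O)c2ccc(OC)c(OC)c2)c(OC)c1 | intermediate
10 | 2-(4-allyl-2,6-dimethoxyphenoxy)-1-(3,4-dimethoxyphenyl)prop-1-en-1-ol (enol of 9, double-bond geometry not defined, formed in the flask) | C=CCc1cc(OC)c(OC(C)=C(O)c2ccc(OC)c(OC)c2)c(OC)c1 | intermediate
11 | (R)-2-(4-allyl-2,6-dimethoxyphenoxy)-1-(3,4-dimethoxyphenyl)propan-1-one (the reacting enantiomer of 9, fed from the enol) | C=CCc1cc(OC)c(O[C@H](C)C(=O)c2ccc(OC)c(OC)c2)c(OC)c1 | intermediate
12 | (1R,2R)-2-(4-allyl-2,6-dimethoxyphenoxy)-1-(3,4-dimethoxyphenyl)propan-1-ol ((7R,8R)-threo) | C=CCc1cc(OC)c(O[C@H](C)[C@H](O)c2ccc(OC)c(OC)c2)c(OC)c1 | intermediate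
13 | [(1R,2R)-2-(4-allyl-2,6-dimethoxyphenoxy)-1-(3,4-dimethoxyphenyl)propoxy]triphenylphosphonium 4-nitrobenzoate (formed in the flask) | C=CCc1cc(OC)c(O[C@H](C)[C@H](O[P+](c3ccccc3)(c3ccccc3)c3ccccc3)c2ccc(OC)c(OC)c2)c(OC)c1.[O-]C(=O)c1ccc([N+](=O)[O-])cc1 | intermediate
14 | (1S,2R)-2-(4-allyl-2,6-dimethoxyphenoxy)-1-(3,4-dimethoxyphenyl)propyl 4-nitrobenzoate ((7S,8R)-erythro) | C=CCc1cc(OC)c(O[C@H](C)[C@@H](OC(=O)c3ccc([N+](=O)[O-])cc3)c2ccc(OC)c(OC)c2)c(OC)c1 | intermediate
15 | (1S,2R)-2-(4-allyl-2,6-dimethoxyphenoxy)-1-(3,4-dimethoxyphenyl)propan-1-ol (CNP0106299.1, (7S,8R)-erythro) | C=CCc1cc(OC)c(O[C@H](C)[C@@H](O)c2ccc(OC)c(OC)c2)c(OC)c1 | target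

Total step count: 7
Longest linear sequence: 6 steps (1 to 3 to 6 to 9 to 12 to 14 to 15; steps 1, 2, 4, 5, 6, 7)

Steps most likely to fail

Step 5. Enolisation at C8 may not keep pace with hydride transfer, so that the reduction runs as a kinetic resolution and both diastereomers form. The discrimination between the two ketone enantiomers by the catalyst may also be weak. Before step 6 the threo relation of 12 would be checked by the H7–H8 coupling and its absolute sense by Mosher esters. The fallback replaces catalyst control by the chiral pool. It sets out from 6 and comes back at 15, so that steps 5 to 7 are not needed. Mitsunobu etherification of 6 with ethyl (S)-lactate (PPh3, DIAD, THF, 0 °C to rt) should give, with inversion, ethyl (R)-2-(4-allyl-2,6-dimethoxyphenoxy)propanoate F1. Treatment with MeNH(OMe)·HCl and iPrMgCl in THF at −20 °C should turn it into the Weinreb amide (R)-2-(4-allyl-2,6-dimethoxyphenoxy)-N-methoxy-N-methylpropanamide F2. Commercial 3,4-dimethoxyphenylmagnesium bromide in THF at 0 °C should then give ketone 11, here isolated as a single enantiomer. Reduction with Zn(BH4)2 in Et2O at −20 °C, with zinc bridging the carbonyl oxygen and the C8 ether oxygen and hydride entering from the side of C8–H, should give the erythro alcohol 15 directly.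

Step 6. Ionisation of the activated benzylic C7–O bond, helped by the para-methoxy group of ring A, would erode the inversion or divert material into elimination. The fallback replaces substitution by a redox inversion. It sets out from 12 and comes back at 15, so that step 7 is not needed. Dess–Martin periodinane with NaHCO3 in CH2Cl2 at 0 °C should oxidise 12 to ketone 11 without base strong enough to touch C8. The same chelation-controlled reduction with Zn(BH4)2 in Et2O at −20 °C should then deliver 15. No new compound arises.

Step 2. At 200 °C the relay through the two dienones may stall, or the allyl ether may cleave and the phenol char. The fallback replaces the sigmatropic shifts by a cross-coupling. It sets out from 1 and comes back at 6, so that step 1 is not needed either. Bromination of 1 with NBS in CHCl3 at −40 °C, directed para by the free hydroxyl, should give 4-bromo-2,6-dimethoxyphenol F3. Suzuki–Miyaura coupling with allylboronic acid pinacol ester (PdCl2(dppf), K2CO3, dioxane–H2O, 80 °C) should then give 6.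

Further compounds
F1 | step 5 | ethyl (R)-2-(4-allyl-2,6-dimethoxyphenoxy)propanoate | C=CCc1cc(OC)c(O[C@H](C)C(=O)OCC)c(OC)c1
F2 | step 5 | (R)-2-(4-allyl-2,6-dimethoxyphenoxy)-N-methoxy-N-methylpropanamide | C=CCc1cc(OC)c(O[C@H](C)C(=O)N(C)OC)c(OC)c1
F0 | step 6 | none | none
F3 | step 2 | 4-bromo-2,6-dimethoxyphenol | COc1cc(Br)cc(OC)c1O
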